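**Retrosynthetic overview**
1. Target 10 ← O-methylation of the free phenol in 9, its 4-hydroxy-3,5-dimethoxybenzyl analogue.
2. 9 ← C2–C3 bond: enamine-catalysed enantioselective α-(4-hydroxybenzyl)ation of aryloxyacetaldehyde 4 by a transient p-quinone methide 6 made from syringyl alcohol 5, then reduction in the same pot. This sets the only stereocenter, (R).
3. 4 ← O-alkylation of 4-allyl-2,6-dimethoxyphenol 1 with bromoacetaldehyde diethyl acetal 2, then acetal hydrolysis.
4. No ring is formed: both benzene rings are bought intact.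

Assumption: the stereocenter in the SMILES is (R) (OAr > CH2OH > CH2Ar > H), and the enamine of 4 reacts as its E isomer on the face away from the CPh2(OSiMe3) group, as α-alkoxyacetaldehydes do with this catalyst class; if the alcohol proves to be (S), the (R)-catalyst is used instead.

Step 1
Reactants: 1 4-allyl-2,6-dimethoxyphenol; 2 2-bromo-1,1-diethoxyethane
Product: 3 5-allyl-2-(2,2-diethoxyethoxy)-1,3-dimethoxybenzene
Conditions: Cs2CO3 (1.5 equiv), 2 (1.5 equiv), DMF, 90 °C, 16 h
Reagents that add atoms: none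
Why: Williamson ether synthesis (SN2 of the caesium phenoxide on the primary bromide); the carbonate base is too weak to isomerise the allyl group to propenyl.

Step 2
Reactants: 3 5-allyl-2-(2,2-diethoxyethoxy)-1,3-dimethoxybenzene
Product: 4 2-(4-allyl-2,6-dimethoxyphenoxy)acetaldehyde
Conditions: 1 M aq HCl/THF 1:2, 50 °C, 3 h; used at once
Reagents that add atoms: water, O
Why: Acid-catalysed acetal hydrolysis; both ortho positions carry OMe, so the usual acid cyclisation of aryloxyacetaldehydes to benzofurans is blocked, and the terminal alkene is inert to dilute acid.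

Step 3
Reactants: 4 2-(4-allyl-2,6-dimethoxyphenoxy)acetaldehyde (1.5 equiv); 5 4-(hydroxymethyl)-2,6-dimethoxyphenol (syringyl alcohol)
Product: 9 (R)-2-(4-allyl-2,6-dimethoxyphenoxy)-3-(4-hydroxy-3,5-dimethoxyphenyl)propan-1-ol, via quinone methide 6 (not isolated), via enamine 7 (not isolated), via aldehyde 8 (not isolated)
Conditions: (S)-α,α-diphenylprolinol trimethylsilyl ether (20 mol%), ClCH2CO2H (20 mol%), CHCl3/HFIP 4:1, 30 °C, 5 added over 8 h; then MeOH, NaBH4 (4 equiv), 0 °C
Reagents that add atoms: none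
Why: Proposed new method: acid/HFIP-assisted loss of water from 5 gives the δ-unsubstituted p-quinone methide 6 (or its O-protonated benzylic cation) at low stationary concentration, the catalyst condenses with 4 to the E-enamine 7 whose one face is blocked by the CPh2(OSiMe3) group, so the exocyclic CH2 of 6 is attacked from the open Re face of the enamine α-carbon (1,6-addition driven by rearomatisation) to set the (R) C–O stereocenter, hydrolysis releases aldehyde 8 and the catalyst, and NaBH4 reduces 8 in the same pot before the α-aryloxy aldehyde can epimerise; the closest known reaction types are the enamine 1,6-addition of aldehydes to preformed δ-aryl di-tert-butyl p-quinone methides and the SN1-type aminocatalytic α-alkylation of aldehydes by benzylic alcohols that ionise to stabilised cations, neither shown for a transient unsubstituted p-quinone methide from a primary 4-hydroxybenzyl alcohol or for an α-aryloxyacetaldehyde donor.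

Step 4
Reactants: 9 (R)-2-(4-allyl-2,6-dimethoxyphenoxy)-3-(4-hydroxy-3,5-dimethoxyphenyl)propan-1-ol
Product: 10 (R)-2-(4-allyl-2,6-dimethoxyphenoxy)-3-(3,4,5-trimethoxyphenyl)propan-1-ol
Conditions: MeI (1.5 equiv), K2CO3 (2 equiv), acetone, 45 °C
Reagents that add atoms: iodomethane, CI
Why: Williamson O-methylation that is chemoselective by acidity, since K2CO3 deprotonates the phenol but not the primary alcohol; the ether stereocenter is not touched.

**Compound list**
1 | 4-allyl-2,6-dimethoxyphenol (methoxyeugenol) | C=CCc1cc(OC)c(O)c(OC)c1 | starting material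
2 | 2-bromo-1,1-diethoxyethane (bromoacetaldehyde diethyl acetal) | CCOC(CBr)OCC | starting material
3 | 5-allyl-2-(2,2-diethoxyethoxy)-1,3-dimethoxybenzene | C=CCc1cc(OC)c(OCC(OCC)OCC)c(OC)c1 | intermediate
4 | 2-(4-allyl-2,6-dimethoxyphenoxy)acetaldehyde | C=CCc1cc(OC)c(OCC=O)c(OC)c1 | intermediate
5 | 4-(hydroxymethyl)-2,6-dimethoxyphenol (syringyl alcohol) | OCc1cc(OC)c(O)c(OC)c1 | starting material
6 | 2,6-dimethoxy-4-methylidenecyclohexa-2,5-dien-1-one (p-quinone methide) | C=C1C=C(OC)C(=O)C(OC)=C1 | intermediate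
7 | (S)-1-[(E)-2-(4-allyl-2,6-dimethoxyphenoxy)ethenyl]-2-[diphenyl(trimethylsilyloxy)methyl]pyrrolidine (enamine of 4) | C=CCc1cc(OC)c(O/C=C/N2CCC[C@H]2C(c2ccccc2)(c2ccccc2)O[Si](C)(C)C)c(OC)c1 | intermediate
8 | (R)-2-(4-allyl-2,6-dimethoxyphenoxy)-3-(4-hydroxy-3,5-dimethoxyphenyl)propanal | C=CCc1cc(OC)c(O[C@@H](C=O)Cc2cc(OC)c(O)c(OC)c2)c(OC)c1 | intermediate
9 | (R)-2-(4-allyl-2,6-dimethoxyphenoxy)-3-(4-hydroxy-3,5-dimethoxyphenyl)propan-1-ol | C=CCc1cc(OC)c(O[C@@H](CO)Cc2cc(OC)c(O)c(OC)c2)c(OC)c1 | intermediate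
10 | (R)-2-(4-allyl-2,6-dimethoxyphenoxy)-3-(3,4,5-trimethoxyphenyl)propan-1-ol | C=CCc1cc(OC)c(O[C@@H](CO)Cc2cc(OC)c(OC)c(OC)c2)c(OC)c1 | target

**Totals**
Total step count: 4. Longest linear sequence: 4 (1 → 3 → 4 → 9 → 10); 5 is bought and enters at step 3.

**Steps most likely to fail, with fallbacks**

The largest risk is step 3, the proposed new step. Ionisation of 5 may be slow, 6 may oligomerise or alkylate the electron-rich ring of 4, the catalyst may be N-benzylated, and the ee for so small an electrophile is unproven. The fallback for step 3 uses known chemistry only; it sets out from compound 1, which is coupled late with a separately made chiral alcohol, and comes back to the route at compound 10.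
- The commercial aryl iodide 5-iodo-1,2,3-trimethoxybenzene F1 undergoes a Heck reaction with allyl alcohol (Pd(OAc)2, Bu4NCl, NaHCO3, DMF, 45 °C) to give 3-(3,4,5-trimethoxyphenyl)propanal F2.
- D-Proline (10 mol%) and nitrosobenzene in CHCl3 at 4 °C convert it by enamine α-aminoxylation into (S)-2-(N-phenylaminooxy)-3-(3,4,5-trimethoxyphenyl)propanal F3.
- NaBH4 in MeOH reduces this in the same flask to (S)-2-(N-phenylaminooxy)-3-(3,4,5-trimethoxyphenyl)propan-1-ol F4.
- Hydrogenolysis of the N–O bond (H2, palladium on carbon, MeOH) gives (S)-3-(3,4,5-trimethoxyphenyl)propane-1,2-diol F5; no alkene is present at this stage.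
- TBSCl and imidazole in CH2Cl2 at 0 °C silylate the primary hydroxyl to give (S)-1-(tert-butyldimethylsilyloxy)-3-(3,4,5-trimethoxyphenyl)propan-2-ol F6.
- A Mitsunobu reaction with phenol 1 (PPh3, DIAD, toluene) inverts the carbinol carbon and gives (R)-tert-butyl[2-(4-allyl-2,6-dimethoxyphenoxy)-3-(3,4,5-trimethoxyphenyl)propoxy]dimethylsilane F7.
- Bu4NF in THF then gives 10.

The second risk is step 1. The bromoacetal is a sluggish electrophile towards a phenoxide flanked by two methoxy groups, and forcing the reaction risks allyl isomerisation. The fallback for step 1 sets out from compound 1 and comes back to the route at compound 4, replacing acetal chemistry by ester chemistry. Compound 1 is alkylated with the far more reactive ethyl bromoacetate (K2CO3, acetone, reflux) to give ethyl 2-(4-allyl-2,6-dimethoxyphenoxy)acetate F8. Partial reduction with (i-Bu)2AlH (1.1 equiv, toluene, −78 °C) then gives 4 directly.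

The third risk is step 2. The free aryloxyacetaldehyde may hydrate or oligomerise under aqueous acid. The fallback for step 2 sets out from compound 1 and comes back to the route at compound 4, making the aldehyde by a non-acidic, anhydrous oxidation. Compound 1 is alkylated with 2-bromoethanol (K2CO3, DMF, 80 °C) to give 2-(4-allyl-2,6-dimethoxyphenoxy)ethan-1-ol F9. Dess–Martin periodinane with NaHCO3 in CH2Cl2 at 0 °C oxidises it to 4 without touching the allyl group.

Further compounds
F1 | step 3 | 5-iodo-1,2,3-trimethoxybenzene | COc1cc(I)cc(OC)c1OC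
F2 | step 3 | 3-(3,4,5-trimethoxyphenyl)propanal | COc1cc(CCC=O)cc(OC)c1OC
F3 | step 3 | (S)-2-(N-phenylaminooxy)-3-(3,4,5-trimethoxyphenyl)propanal | c1ccc(NO[C@H](C=O)Cc2cc(OC)c(OC)c(OC)c2)cc1
F4 | step 3 | (S)-2-(N-phenylaminooxy)-3-(3,4,5-trimethoxyphenyl)propan-1-ol | c1ccc(NO[C@H](CO)Cc2cc(OC)c(OC)c(OC)c2)cc1
F5 | step 3 | (S)-3-(3,4,5-trimethoxyphenyl)propane-1,2-diol | O[C@H](CO)Cc1cc(OC)c(OC)c(OC)c1
F6 | step 3 | (S)-1-(tert-butyldimethylsilyloxy)-3-(3,4,5-trimethoxyphenyl)propan-2-ol | O[C@H](CO[Si](C)(C)C(C)(C)C)Cc1cc(OC)c(OC)c(OC)c1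
F7 | step 3 | (R)-tert-butyl[2-(4-allyl-2,6-dimethoxyphenoxy)-3-(3,4,5-trimethoxyphenyl)propoxy]dimethylsilane | C=CCc1cc(OC)c(O[C@@H](CO[Si](C)(C)C(C)(C)C)Cc2cc(OC)c(OC)c(OC)c2)c(OC)c1
F8 | step 1 | ethyl 2-(4-allyl-2,6-dimethoxyphenoxy)acetate | C=CCc1cc(OC)c(OCC(=O)OCC)c(OC)c1
F9 | step 2 | 2-(4-allyl-2,6-dimethoxyphenoxy)ethan-1-ol | C=CCc1cc(OC)c(OCCO)c(OC)c1
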